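**Retrosynthetic overview**
1. Last disconnection: the threo (7''R,8''R) arylglycerol ether is cut at C7''–C8'' (Evans syn-aldol of an aryloxyacetyl imide built on the free syringyl phenol of the core); both phenols travel as tosylates and are freed together at the end.
2. Core: ether ring A (C7–O–C9'–C8'–C8) is cut at O–C9' (Williamson closure at the primary carbon, C7 untouched) and traced to a γ-lactone (C9' as C=O); the endo aryl at C7' of ring B (C7'–O–C9–C8–C8') is traced to a C7'=C8' enol ether that takes up hydride on the convex face.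
3. Key disconnection C8–C8' (the ring-fusion bond): oxidative radical annulation of the aroylacetate of an (R)-1-arylprop-2-en-1-ol with Mn(OAc)3/Cu(OAc)2; ring A forms first (as lactone, by the C8–C8' bond), ring B second in the same flask (as dihydrofuran, by the C9–O bond); ring A is later opened by hydride and closed again as the ether.
4. Enabling feature: in the 3,7-dioxabicyclo[3.3.0]octane the fusion carbon C8' lies between the oxygen-bearing carbons C9' (ring A) and C7' (ring B), so it can be the α-carbon of a β-keto ester; the fusion carbon C8 carries C9H2–O and can be the internal carbon of a vinyl group on the carbinol C7; C9 and C7' are 1,4-related across C8–C8', so the bond joins two donor carbons and is made by oxidation.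
5. Building blocks: vanillin, vinylmagnesium bromide, 4-(benzyloxy)-3,5-dimethoxybenzoic acid, Meldrum's acid, syringaldehyde and (S)-4-benzyloxazolidin-2-one; the single stereocentre C7 (Sharpless kinetic resolution) controls all four core centres.

Key step: step 6

Remark: lignan numbering is used (guaiacyl unit C7–C9, core syringyl unit C7'–C9', side chain C7''–C9''); read from the SMILES, the guaiacyl ring is exo (H-7 trans to H-8), the syringyl ring is endo (H-7' cis to H-8') and the side chain is threo (7''R,8''R).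

**Route**

Step 1
Reactants: 1 vanillin
Product: 2 vanillin tosylate (4-formyl-2-methoxyphenyl 4-methylbenzenesulfonate)
Conditions: TsCl, Et3N, DMAP (cat.), CH2Cl2, 0 °C to rt
Reagents that add atoms: p-toluenesulfonyl chloride, Cc1ccc(cc1)S(Cl)(=O)=O
Why: O-sulfonylation of the phenol should be clean, and the tosylate is chosen because it is electron-withdrawing, so that the benzylic carbon of this ring resists ionisation in the allylic ester, the lactone and the acidic reduction that follow.

Step 2
Reactants: 2 vanillin tosylate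
Product: 3 racemic 4-(1-hydroxyprop-2-en-1-yl)-2-methoxyphenyl 4-methylbenzenesulfonate
Conditions: CH2=CHMgBr, THF, −78 °C; then H2O (pH 7 buffer)
Reagents that add atoms: vinylmagnesium bromide, C=C[Mg]Br
Why: Grignard 1,2-addition to the aldehyde at −78 °C should outrun attack at the aryl sulfonate and gives the racemic allylic alcohol.

Step 3
Reactants: 3 racemic allylic alcohol
Product: 4 4-[(1R)-1-hydroxyprop-2-en-1-yl]-2-methoxyphenyl 4-methylbenzenesulfonate
Conditions: Ti(OiPr)4, D-(−)-diisopropyl tartrate, t-BuOOH (0.6 equiv), 4 Å molecular sieves, CH2Cl2, −20 °C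
Reagents that add atoms: none
Why: Sharpless kinetic resolution, in which the D-(−)-tartrate complex epoxidises the (S)-alcohol faster, so that (R)-4 should remain in high enantiomeric purity once the reaction is taken beyond half conversion.

Step 4
Reactants: 5 4-(benzyloxy)-3,5-dimethoxybenzoic acid; 6 Meldrum's acid
Product: 7 5-{[4-(benzyloxy)-3,5-dimethoxyphenyl](hydroxy)methylidene}-2,2-dimethyl-1,3-dioxane-4,6-dione
Conditions: DCC, DMAP, CH2Cl2, 0 °C to rt
Reagents that add atoms: none
Why: Carbodiimide-mediated C-acylation of Meldrum's acid gives the stable enol form of the acyl Meldrum's acid.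

Step 5
Reactants: 4 (R)-allylic alcohol; 7 acyl Meldrum's acid
Product: 9 (1R)-1-[3-methoxy-4-(tosyloxy)phenyl]prop-2-en-1-yl 3-[4-(benzyloxy)-3,5-dimethoxyphenyl]-3-oxopropanoate, via aroylketene 8 (not isolated)
Conditions: toluene, 85 °C
Reagents that add atoms: none
Why: Thermal cycloreversion of the acyl Meldrum's acid releases the aroylketene, which the secondary alcohol should trap under neutral conditions (acylketene esterification), so that the stereocentre and the allylic system of 4 are not disturbed.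

Step 6
Reactants: 9 allylic aroylacetate
Product: 10 (3R,3aS)-6-[4-(benzyloxy)-3,5-dimethoxyphenyl]-3-[3-methoxy-4-(tosyloxy)phenyl]-3a,4-dihydro-1H,3H-furo[3,4-c]furan-1-one (ring A as γ-lactone, ring B as dihydrofuran with the C7'=C8' enol ether)
Conditions: Mn(OAc)3·2H2O (2.2 equiv), Cu(OAc)2·H2O (0.5 equiv), degassed AcOH, 50 °C
Reagents that add atoms: none
Why: Proposed new method: Mn(OAc)3 forms the trivalent-manganese enolate of the aroylacetate and, by inner-sphere electron transfer, the electrophilic radical at C8', which adds 5-exo-trig to the internal vinyl carbon C8 (a union of an enolate carbon with a nucleophilic alkene carbon, that is of two donor carbons); the primary C9 radical is captured by Cu(OAc)2, the organocopper intermediate is displaced by the neighbouring enol oxygen of the aryl ketone through a six-membered oxa-cupracycle, and loss of a proton leaves the C7'=C8' enol ether, the monovalent copper being re-oxidised by Mn(OAc)3. The closest known reaction types are the Mn(OAc)3-mediated dihydrofuran annulation of β-keto esters with terminal alkenes and the Mn(OAc)3/Cu(OAc)2 oxidative cyclisation of allylic malonates and acetoacetates to γ-lactones; new is their combination across an ester tether with a primary radical terminus. Ring A closes as a γ-lactone by 5-exo-trig radical C–C bond formation (C8'–C8), and ring B closes as a 2-aryl-4,5-dihydrofuran by C–O bond formation at C9 (5-exo-tet attack of the enol oxygen, formally a reductive elimination from copper). The only new stereocentre, C8, is set by the allylic stereocentre C7: in the chair-like Beckwith transition state the aryl group is pseudo-equatorial, so C9 ends trans to the aryl group on the lactone. The step needs O-capture at C9 to win over C-capture (cyclopropane), β-hydride loss and attack on the aroyl ring, which the strongly enolised aroyl group held next to C9 should secure; the product has no enolisable α-hydrogen and so should not be over-oxidised, and the electron-withdrawing tosylate keeps the benzylic allylic ester from ionising in warm acetic acid.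

Step 7
Reactants: 10 dihydrofuran-fused lactone
Product: 11 (3R,3aS,6S,6aR)-6-[4-(benzyloxy)-3,5-dimethoxyphenyl]-3-[3-methoxy-4-(tosyloxy)phenyl]tetrahydro-1H,3H-furo[3,4-c]furan-1-one (3-aryl exo, 6-aryl endo)
Conditions: Et3SiH (5 equiv), TFA (10 equiv), CH2Cl2, 0 °C to rt
Reagents that add atoms: none
Why: Ionic hydrogenation, in which protonation of the vinylogous carbonate gives an oxocarbenium ion at C7' to which Et3SiH should deliver hydride on the convex face (the face of H-8) while protonation at C8' can only give the cis-fused bicycle, so that the aryl group at C7' ends endo (H-7', H-8' and H-8 all cis), the lactone carbonyl next to C7' and the tosylate on the other ring disfavouring ionisation of either benzylic C–O bond.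

Step 8
Reactants: 11 bicyclic lactone
Product: 12 (R)-{(3S,4S,5S)-5-[4-(benzyloxy)-3,5-dimethoxyphenyl]-4-(hydroxymethyl)oxolan-3-yl}[3-methoxy-4-(tosyloxy)phenyl]methanol
Conditions: LiBH4, THF, 0 °C to rt
Reagents that add atoms: none
Why: Hydride reduction of the γ-lactone with LiBH4 should give the 1,4-diol without touching a stereocentre, the aryl sulfonate or the benzyl ether.

Step 9
Reactants: 12 diol
Product: 14 4-{(1R,3aS,4S,6aS)-4-[4-(benzyloxy)-3,5-dimethoxyphenyl]tetrahydro-1H,3H-furo[3,4-c]furan-1-yl}-2-methoxyphenyl 4-methylbenzenesulfonate, via primary monotosylate 13 (not isolated)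
Conditions: TsCl (1.1 equiv), pyridine, 0 °C; then 45 °C
Reagents that add atoms: none
Why: Chemoselective sulfonylation of the primary alcohol followed by 5-exo-tet Williamson closure by the benzylic hydroxyl forms the C–O bond at the primary carbon C9', so that C7 keeps its configuration and no benzylic cation arises that could epimerise the endo aryl centre.

Step 10
Reactants: 14 benzyl-protected furofuran
Product: 15 4-[(1R,3aS,4S,6aS)-4-(4-hydroxy-3,5-dimethoxyphenyl)tetrahydro-1H,3H-furo[3,4-c]furan-1-yl]-2-methoxyphenyl 4-methylbenzenesulfonate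
Conditions: H2 (1 atm), 10% Pd/C, EtOAc, rt, stopped at full conversion
Reagents that add atoms: none
Why: Catalytic hydrogenolysis of the aryl benzyl ether should be much faster than cleavage of the dialkyl benzylic ethers of the bicycle and leaves the aryl tosylate intact.

Step 11
Reactants: 16 (S)-4-benzyloxazolidin-2-one
Product: 17 (4S)-4-benzyl-3-(bromoacetyl)-1,3-oxazolidin-2-one
Conditions: n-BuLi, THF, −78 °C; then BrCH2COBr, −78 °C
Reagents that add atoms: bromoacetyl bromide, BrCC(Br)=O
Why: N-acylation of the lithiated oxazolidinone with the acid bromide gives the bromoacetyl imide.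

Step 12
Reactants: 15 syringyl phenol of the core; 17 bromoacetyl imide
Product: 18 aryloxyacetyl imide (the phenol oxygen of 15 carries CH2C(=O)–N of the (4S)-4-benzyl-2-oxo-oxazolidin-3-yl group)
Conditions: K2CO3, acetone, rt
Reagents that add atoms: none
Why: Williamson ether synthesis, in which the phenoxide should displace the reactive α-bromo imide under mild carbonate conditions that leave the imide and the aryl tosylate alone.

Step 13
Reactants: 19 syringaldehyde
Product: 20 4-formyl-2,6-dimethoxyphenyl 4-methylbenzenesulfonate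
Conditions: TsCl, Et3N, DMAP (cat.), CH2Cl2, rt
Reagents that add atoms: p-toluenesulfonyl chloride, Cc1ccc(cc1)S(Cl)(=O)=O
Why: O-sulfonylation gives an aldehyde whose later benzylic alcohol is deactivated toward ionisation and whose protecting group leaves together with the other tosylate.

Step 14
Reactants: 18 aryloxyacetyl imide; 20 syringaldehyde tosylate
Product: 23 syn-aldol adduct (imide with 2S,3R acyl chain: 2-aryloxy-3-hydroxy-3-[3,5-dimethoxy-4-(tosyloxy)phenyl]propanoyl), via boron enolate 21 (not isolated), via boron aldolate 22 (not isolated)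
Conditions: Bu2BOTf, i-Pr2NEt, CH2Cl2, −78 to 0 °C; 20, −78 to 0 °C; then pH 7 buffer, MeOH, 30% H2O2, 0 °C
Reagents that add atoms: none
Why: Evans syn-aldol reaction, in which the Z-boron enolate reacts through a chair-like Zimmerman–Traxler transition state on the enolate face opposite the benzyl group of the (S)-auxiliary, which should give the syn adduct that corresponds to the threo (7''R,8''R) side chain.

Step 15
Reactants: 23 aldol adduct
Product: 24 bis-tosylate of the target (side chain (1R,2R)-1,3-dihydroxy-1-arylpropan-2-yl ether)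
Conditions: LiBH4, THF, MeOH (1 equiv), 0 °C
Reagents that add atoms: none
Why: Reductive cleavage of the N-acyl oxazolidinone with LiBH4 should give the primary alcohol C9'' and release the auxiliary without epimerising the α-aryloxy centre.

Step 16
Reactants: 24 bis-tosylate
Product: 25 target, 4-[(1R,3aS,4S,6aS)-4-(4-{[(1R,2R)-1,3-dihydroxy-1-(4-hydroxy-3,5-dimethoxyphenyl)propan-2-yl]oxy}-3,5-dimethoxyphenyl)tetrahydro-1H,3H-furo[3,4-c]furan-1-yl]-2-methoxyphenol
Conditions: KOH, MeOH/H2O, 65 °C; then 1 M HCl to pH 5, 0 °C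
Reagents that add atoms: none
Why: Alkaline hydrolysis of the two aryl sulfonates (hydroxide attack at sulfur) should free both phenols, the dialkyl benzylic ethers and the alkyl aryl ether being stable to base at this temperature.

**Compound list**
1 | vanillin | COc1cc(C=O)ccc1O | starting material
2 | 4-formyl-2-methoxyphenyl 4-methylbenzenesulfonate | COc1cc(C=O)ccc1OS(=O)(=O)c1ccc(C)cc1 | intermediate
3 | racemic 4-(1-hydroxyprop-2-en-1-yl)-2-methoxyphenyl 4-methylbenzenesulfonate | C=CC(O)c1ccc(OS(=O)(=O)c2ccc(C)cc2)c(OC)c1 | intermediate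
4 | 4-[(1R)-1-hydroxyprop-2-en-1-yl]-2-methoxyphenyl 4-methylbenzenesulfonate | C=C[C@@H](O)c1ccc(OS(=O)(=O)c2ccc(C)cc2)c(OC)c1 | intermediate
5 | 4-(benzyloxy)-3,5-dimethoxybenzoic acid | OC(=O)c1cc(OC)c(OCc2ccccc2)c(OC)c1 | starting material
6 | Meldrum's acid (2,2-dimethyl-1,3-dioxane-4,6-dione) | CC1(C)OC(=O)CC(=O)O1 | starting material
7 | 5-{[4-(benzyloxy)-3,5-dimethoxyphenyl](hydroxy)methylidene}-2,2-dimethyl-1,3-dioxane-4,6-dione | CC1(C)OC(=O)C(=C(O)c2cc(OC)c(OCc3ccccc3)c(OC)c2)C(=O)O1 | intermediate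
8 | aroylketene, 3-[4-(benzyloxy)-3,5-dimethoxyphenyl]-3-oxoprop-1-en-1-one | O=C=CC(=O)c1cc(OC)c(OCc2ccccc2)c(OC)c1 | intermediate
9 | (1R)-1-[3-methoxy-4-(tosyloxy)phenyl]prop-2-en-1-yl 3-[4-(benzyloxy)-3,5-dimethoxyphenyl]-3-oxopropanoate | C=C[C@@H](OC(=O)CC(=O)c1cc(OC)c(OCc2ccccc2)c(OC)c1)c1ccc(OS(=O)(=O)c2ccc(C)cc2)c(OC)c1 | intermediate
10 | (3R,3aS)-6-[4-(benzyloxy)-3,5-dimethoxyphenyl]-3-[3-methoxy-4-(tosyloxy)phenyl]-3a,4-dihydro-1H,3H-furo[3,4-c]furan-1-one | COc1cc([C@@H]2OC(=O)C3=C(c4cc(OC)c(OCc5ccccc5)c(OC)c4)OC[C@@H]23)ccc1OS(=O)(=O)c1ccc(C)cc1 | intermediate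
11 | (3R,3aS,6S,6aR)-6-[4-(benzyloxy)-3,5-dimethoxyphenyl]-3-[3-methoxy-4-(tosyloxy)phenyl]tetrahydro-1H,3H-furo[3,4-c]furan-1-one | COc1cc([C@@H]2OC(=O)[C@@H]3[C@H]2CO[C@@H]3c2cc(OC)c(OCc3ccccc3)c(OC)c2)ccc1OS(=O)(=O)c1ccc(C)cc1 | intermediate
12 | (R)-{(3S,4S,5S)-5-[4-(benzyloxy)-3,5-dimethoxyphenyl]-4-(hydroxymethyl)oxolan-3-yl}[3-methoxy-4-(tosyloxy)phenyl]methanol | COc1cc([C@H](O)[C@@H]2CO[C@H](c3cc(OC)c(OCc4ccccc4)c(OC)c3)[C@@H]2CO)ccc1OS(=O)(=O)c1ccc(C)cc1 | intermediate
13 | primary monotosylate of 12 (tosyloxymethyl at C4 of the oxolane, benzylic OH free) | COc1cc([C@H](O)[C@@H]2CO[C@H](c3cc(OC)c(OCc4ccccc4)c(OC)c3)[C@@H]2COS(=O)(=O)c2ccc(C)cc2)ccc1OS(=O)(=O)c1ccc(C)cc1 | intermediate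
14 | 4-{(1R,3aS,4S,6aS)-4-[4-(benzyloxy)-3,5-dimethoxyphenyl]tetrahydro-1H,3H-furo[3,4-c]furan-1-yl}-2-methoxyphenyl 4-methylbenzenesulfonate | COc1cc([C@@H]2OC[C@@H]3[C@H]2CO[C@@H]3c2cc(OC)c(OCc3ccccc3)c(OC)c2)ccc1OS(=O)(=O)c1ccc(C)cc1 | intermediate
15 | 4-[(1R,3aS,4S,6aS)-4-(4-hydroxy-3,5-dimethoxyphenyl)tetrahydro-1H,3H-furo[3,4-c]furan-1-yl]-2-methoxyphenyl 4-methylbenzenesulfonate | COc1cc([C@@H]2OC[C@@H]3[C@H]2CO[C@@H]3c2cc(OC)c(O)c(OC)c2)ccc1OS(=O)(=O)c1ccc(C)cc1 | intermediate
16 | (S)-4-benzyloxazolidin-2-one | O=C1N[C@@H](Cc2ccccc2)CO1 | starting material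
17 | (4S)-4-benzyl-3-(bromoacetyl)-1,3-oxazolidin-2-one | BrCC(=O)N1C(=O)OC[C@@H]1Cc1ccccc1 | intermediate
18 | 4-[(1R,3aS,4S,6aS)-4-(4-{2-[(4S)-4-benzyl-2-oxo-1,3-oxazolidin-3-yl]-2-oxoethoxy}-3,5-dimethoxyphenyl)tetrahydro-1H,3H-furo[3,4-c]furan-1-yl]-2-methoxyphenyl 4-methylbenzenesulfonate | COc1cc([C@@H]2OC[C@@H]3[C@H]2CO[C@@H]3c2cc(OC)c(OCC(=O)N3C(=O)OC[C@@H]3Cc3ccccc3)c(OC)c2)ccc1OS(=O)(=O)c1ccc(C)cc1 | intermediate
19 | syringaldehyde | COc1cc(C=O)cc(OC)c1O | starting material
20 | 4-formyl-2,6-dimethoxyphenyl 4-methylbenzenesulfonate | COc1cc(C=O)cc(OC)c1OS(=O)(=O)c1ccc(C)cc1 | intermediate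
21 | Z-dibutylboron enolate of 18 | COc1cc([C@@H]2OC[C@@H]3[C@H]2CO[C@@H]3c2cc(OC)c(O/C=C(\OB(CCCC)CCCC)N3C(=O)OC[C@@H]3Cc3ccccc3)c(OC)c2)ccc1OS(=O)(=O)c1ccc(C)cc1 | intermediate
22 | dibutylboron aldolate of 23 | COc1cc([C@@H]2OC[C@@H]3[C@H]2CO[C@@H]3c2cc(OC)c(O[C@H](C(=O)N3C(=O)OC[C@@H]3Cc3ccccc3)[C@H](OB(CCCC)CCCC)c3cc(OC)c(OS(=O)(=O)c4ccc(C)cc4)c(OC)c3)c(OC)c2)ccc1OS(=O)(=O)c1ccc(C)cc1 | intermediate
23 | syn-aldol adduct, (4S)-4-benzyl-3-[(2S,3R)-2-(core aryloxy)-3-hydroxy-3-(3,5-dimethoxy-4-tosyloxyphenyl)propanoyl]oxazolidin-2-one | COc1cc([C@@H]2OC[C@@H]3[C@H]2CO[C@@H]3c2cc(OC)c(O[C@H](C(=O)N3C(=O)OC[C@@H]3Cc3ccccc3)[C@H](O)c3cc(OC)c(OS(=O)(=O)c4ccc(C)cc4)c(OC)c3)c(OC)c2)ccc1OS(=O)(=O)c1ccc(C)cc1 | intermediate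
24 | bis-tosylate of the target, side chain (1R,2R)-1,3-dihydroxy-1-[3,5-dimethoxy-4-(tosyloxy)phenyl]propan-2-yl ether | COc1cc([C@@H]2OC[C@@H]3[C@H]2CO[C@@H]3c2cc(OC)c(O[C@H](CO)[C@H](O)c3cc(OC)c(OS(=O)(=O)c4ccc(C)cc4)c(OC)c3)c(OC)c2)ccc1OS(=O)(=O)c1ccc(C)cc1 | intermediate
25 | 4-[(1R,3aS,4S,6aS)-4-(4-{[(1R,2R)-1,3-dihydroxy-1-(4-hydroxy-3,5-dimethoxyphenyl)propan-2-yl]oxy}-3,5-dimethoxyphenyl)tetrahydro-1H,3H-furo[3,4-c]furan-1-yl]-2-methoxyphenol | COc1cc([C@@H]2OC[C@@H]3[C@H]2CO[C@@H]3c2cc(OC)c(O[C@H](CO)[C@H](O)c3cc(OC)c(O)c(OC)c3)c(OC)c2)ccc1O | target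

**Step count and risks**

Total step count: 16. Longest linear sequence: 13 steps (1, 2, 3, 5, 6, 7, 8, 9, 10, 12, 14, 15, 16).

Most likely to fail, first: step 6. After the 5-exo closure the primary radical or its organocopper form may be diverted to C-alkylation (cyclopropane), to β-hydride loss or to attack on the aroyl ring, or the ester-tethered radical may cyclise too slowly and oligomerise. The fallback sets out from 9 and comes back at 10 by known chemistry. Diazo transfer to 9 (4-acetamidobenzenesulfonyl azide, Et3N, MeCN) should give the α-diazo β-keto ester F1. Intramolecular cyclopropanation with Rh2(OAc)4 (CH2Cl2, 40 °C) should give the 1-aroyl-3-oxabicyclo[3.1.0]hexan-2-one F2, with the same C8–C8' bond and the aryl group trans to the cyclopropane methylene. A Cloke–Wilson ring expansion (MgI2, THF, 60 °C: iodide opens the doubly activated cyclopropane at the CH2 carbon and the enolate oxygen recloses) should then give 10.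

Second: step 7. The electron-poor enol ether may be activated too weakly, or the acid may cause reductive opening of the new benzylic C–O bond, loss of the benzyl ether, or erosion of the convex-face preference. The fallback sets out from 10 and comes back at 11: heterogeneous hydrogenation over 5% Rh/Al2O3 (H2, 4 atm, EtOAc, rt) adds both hydrogens syn on the convex face under neutral conditions; no further compound F0 arises.

Third: step 14. The boron triflate may open or epimerise the acid-labile endo-aryl benzylic ether of the core, or enolisation of the hindered aryloxyacetyl imide may be sluggish and lower the facial control. The fallback sets out from 15 and comes back at 24; it sets C7'' by asymmetric reduction instead of an aldol. Alkylation of 15 with ethyl bromoacetate (K2CO3, acetone) gives the aryloxyacetate F3. Its lithium enolate (LiHMDS, THF, −78 °C) adds to 20 to give the hydroxy ester F4 as a diastereomer mixture. Dess–Martin oxidation gives the configurationally labile α-aryloxy β-keto ester F5. Noyori-type transfer hydrogenation with dynamic kinetic resolution (RuCl(p-cymene)[(S,S)-TsDPEN], HCO2H/Et3N) should give the syn (2S,3R) hydroxy ester F6. LiBH4 reduction then gives 24.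

**Further compounds**
F1 | step 6 | (1R)-1-[3-methoxy-4-(tosyloxy)phenyl]prop-2-en-1-yl 3-[4-(benzyloxy)-3,5-dimethoxyphenyl]-2-diazo-3-oxopropanoate | C=C[C@@H](OC(=O)C(=[N+]=[N-])C(=O)c1cc(OC)c(OCc2ccccc2)c(OC)c1)c1ccc(OS(=O)(=O)c2ccc(C)cc2)c(OC)c1
F2 | step 6 | (4R)-1-[4-(benzyloxy)-3,5-dimethoxybenzoyl]-4-[3-methoxy-4-(tosyloxy)phenyl]-3-oxabicyclo[3.1.0]hexan-2-one, aryl trans to the cyclopropane CH2 | COc1cc([C@@H]2OC(=O)[C@@]3(C(=O)c4cc(OC)c(OCc5ccccc5)c(OC)c4)C[C@@H]23)ccc1OS(=O)(=O)c1ccc(C)cc1
F0 | step 7 | none | none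
F3 | step 14 | ethyl 2-(core aryloxy)acetate (15 alkylated at the syringyl oxygen with CH2CO2Et) | COc1cc([C@@H]2OC[C@@H]3[C@H]2CO[C@@H]3c2cc(OC)c(OCC(=O)OCC)c(OC)c2)ccc1OS(=O)(=O)c1ccc(C)cc1
F4 | step 14 | ethyl 2-(core aryloxy)-3-hydroxy-3-[3,5-dimethoxy-4-(tosyloxy)phenyl]propanoate, mixture at C2 and C3 | COc1cc([C@@H]2OC[C@@H]3[C@H]2CO[C@@H]3c2cc(OC)c(OC(C(=O)OCC)C(O)c3cc(OC)c(OS(=O)(=O)c4ccc(C)cc4)c(OC)c3)c(OC)c2)ccc1OS(=O)(=O)c1ccc(C)cc1
F5 | step 14 | ethyl 2-(core aryloxy)-3-[3,5-dimethoxy-4-(tosyloxy)phenyl]-3-oxopropanoate, C2 labile | COc1cc([C@@H]2OC[C@@H]3[C@H]2CO[C@@H]3c2cc(OC)c(OC(C(=O)OCC)C(=O)c3cc(OC)c(OS(=O)(=O)c4ccc(C)cc4)c(OC)c3)c(OC)c2)ccc1OS(=O)(=O)c1ccc(C)cc1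
F6 | step 14 | ethyl (2S,3R)-2-(core aryloxy)-3-hydroxy-3-[3,5-dimethoxy-4-(tosyloxy)phenyl]propanoate, syn | COc1cc([C@@H]2OC[C@@H]3[C@H]2CO[C@@H]3c2cc(OC)c(O[C@H](C(=O)OCC)[C@H](O)c3cc(OC)c(OS(=O)(=O)c4ccc(C)cc4)c(OC)c3)c(OC)c2)ccc1OS(=O)(=O)c1ccc(C)cc1
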